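**Plan**

1. Ring numbering used throughout: C1 is the oxygen-bearing quaternary carbon, C2 the allylic CH2, C3=C4 the alkene (C4 carries CH3), C5 and C6 the remaining CH2 groups. The isopropyl group on C1 is traced back to a formyl group (isopropyl ⇐ isopropenyl ⇐ acetyl ⇐ CHO).
2. The cyclohexene is then cut at C1–C2 and C5–C6 (retro-[4+2]) into isoprene and a 2-(aroyloxy)acrolein that already carries the complete 4-methoxy-3,5-diprenylbenzoyl group.
3. The feature that allows this: the C3=C4 double bond lies 1,4 between the methyl-bearing C4 and the quaternary C1, and C1 carries the ester oxygen plus a carbon that can be CHO. This is the "para" Diels–Alder adduct of isoprene and a captodative acrolein.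
4. The acrolein is cut at its enol-ester C–O bond (aroyl chloride plus the enolate of 2,2-dimethyl-1,3-dioxan-5-one, then retro-hetero-Diels–Alder loss of acetone). The acid is cut at its two aryl–CH2 bonds (double Stille prenylation).
5. Forward order: arene (steps 1–3), dienophile (steps 4–5), the only ring (step 6), CHO to isopropyl (steps 7–10). The aroyl group stays on the C1 oxygen from step 6 onwards.
6. Stereochemistry: the single stereocentre (C1, R) is set in step 6 by a chiral primary ammonium catalyst acting through its iminium ion. It is quaternary and no later step breaks a bond to it.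

Key step: step 6

Assumption: the (R,R)-triamine salt is taken to leave open the Re face at C2 of the bound acrolein (priorities O > CHO > CH2), which gives the R adduct; if the sense of induction proves opposite, the mirror-image triamine from the L-amino acids is used and nothing else changes.

Remark: the triamine catalyst is not purchased; it is made in three routine operations (coupling of Boc-D-Phe-OH with D-leucine pyrrolidide, Boc removal, LiAlH4 reduction of both amides) and is not counted in the steps. Prenyl = 3-methylbut-2-en-1-yl.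

**Step 1**
Reactants: 1 3,5-dibromo-4-hydroxybenzoic acid
Product: 2 methyl 3,5-dibromo-4-methoxybenzoate
Conditions: MeI (3 equiv), K2CO3 (3 equiv), DMF, 40 °C
Reagents that add atoms: iodomethane, CI
Why: Double SN2 methylation (Williamson ether synthesis and carboxylate alkylation) of the phenoxide–carboxylate dianion; the acidic 2,6-dibromophenol is fully ionised by carbonate.

**Step 2**
Reactants: 2 methyl 3,5-dibromo-4-methoxybenzoate; 3 tributyl(3-methylbut-2-en-1-yl)stannane
Product: 4 methyl 4-methoxy-3,5-bis(3-methylbut-2-en-1-yl)benzoate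
Conditions: prenylstannane (2.4 equiv), Pd(PPh3)4 (5 mol %), DMF, 100 °C, degassed
Reagents that add atoms: none
Why: Twofold Stille coupling of an ester-activated aryl bromide with an allylic stannane; reductive elimination from the prenylpalladium intermediate at its unsubstituted terminus should give the linear prenyl groups, and the ester and ether are inert.

**Step 3**
Reactants: 4 methyl 4-methoxy-3,5-bis(3-methylbut-2-en-1-yl)benzoate
Product: 5 4-methoxy-3,5-bis(3-methylbut-2-en-1-yl)benzoic acid
Conditions: LiOH·H2O (3 equiv), THF/MeOH/H2O, 50 °C; then 1 M HCl to pH 3, 0 °C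
Reagents that add atoms: lithium hydroxide, [Li+].[OH-]
Why: Saponification of an unhindered benzoate by acyl–oxygen cleavage; the cold, brief acidification spares the prenyl alkenes.

**Step 4**
Reactants: 5 4-methoxy-3,5-bis(3-methylbut-2-en-1-yl)benzoic acid; 6 2,2-dimethyl-1,3-dioxan-5-one
Product: 9 2,2-dimethyl-4H-1,3-dioxin-5-yl 4-methoxy-3,5-bis(3-methylbut-2-en-1-yl)benzoate, via aroyl chloride 7 (not isolated), via potassium enolate 8 (not isolated)
Conditions: 5, 1-chloro-N,N,2-trimethylprop-1-en-1-amine (1.0 equiv), CH2Cl2, 0 °C → rt; separately 6, KN(SiMe3)2 (1.0 equiv), THF, −78 °C; chloride solution added to the enolate, −78 → 0 °C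
Reagents that add atoms: none
Why: The chloroenamine (Ghosez reagent) makes the acid chloride without releasing HCl, so the prenyl groups are safe; the hard aroyl chloride then acylates the dissociated potassium enolate on oxygen (enol ester formation) to give the 5-acyloxy-4H-1,3-dioxin.

**Step 5**
Reactants: 9 2,2-dimethyl-4H-1,3-dioxin-5-yl 4-methoxy-3,5-bis(3-methylbut-2-en-1-yl)benzoate
Product: 10 3-oxoprop-1-en-2-yl 4-methoxy-3,5-bis(3-methylbut-2-en-1-yl)benzoate
Conditions: toluene, 110 °C, N2 sweep to remove acetone, BHT (trace); used crude at once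
Reagents that add atoms: none
Why: Retro-hetero-Diels–Alder cycloreversion of the 4H-1,3-dioxin expels acetone and unveils the 2-(acyloxy)acrolein; removal of acetone makes it irreversible, and aryl-bound prenyl groups have no thermal pathway at this temperature.

**Step 6**
Reactants: 10 3-oxoprop-1-en-2-yl 4-methoxy-3,5-bis(3-methylbut-2-en-1-yl)benzoate; 11 isoprene
Product: 12 (1R)-1-formyl-4-methylcyclohex-3-en-1-yl 4-methoxy-3,5-bis(3-methylbut-2-en-1-yl)benzoate
Conditions: isoprene in fourfold excess, (2R)-N1-[(2R)-4-methyl-1-(pyrrolidin-1-yl)pentan-2-yl]-3-phenylpropane-1,2-diamine (10 mol %), C6F5SO3H (27.5 mol %), EtNO2, 0 °C → rt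
Reagents that add atoms: none
Why: The primary ammonium group of the catalyst condenses reversibly with the aldehyde of 10 to an aldiminium ion whose lowered LUMO undergoes a concerted, asynchronous [4+2] cycloaddition with isoprene, and the water formed in the condensation hydrolyses the product iminium ion and turns the catalyst over, so all atoms of 10 and 11 end up in 12. The closest known reaction type is the organoammonium-salt-catalysed enantioselective Diels–Alder reaction of 2-(acyloxy)acroleins with dienes, in which 4-methoxybenzoyl-type acyl groups are the favoured ones. The cyclohexene ring is closed by an intermolecular suprafacial–suprafacial [4+2] cycloaddition that forms C5–C6 and C1–C2 in one event, with C5–C6 bonding in advance. The quaternary C1 is the only new stereocentre, and its R configuration is controlled by the catalyst: its benzyl and isobutyl groups, together with hydrogen bonding from a second ammonium N–H to the acyloxy carbonyl, should hold the iminium in one conformation and leave the Re face at the acrolein α-carbon open to the diene. The step needs "para" regioselectivity, secured by bonding of the diene terminus next to the methyl-bearing carbon (largest HOMO coefficient) to the β-CH2 of the iminium (largest LUMO coefficient). It also needs chemoselectivity, secured because the isolated trisubstituted prenyl alkenes are neither dienes nor activated dienophiles and because all sulfonic acid is bound as ammonium salt (2.75 equiv for three nitrogens), so no free strong acid meets the prenyl groups or isoprene.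

**Step 7**
Reactants: 12 (1R)-1-formyl-4-methylcyclohex-3-en-1-yl 4-methoxy-3,5-bis(3-methylbut-2-en-1-yl)benzoate
Product: 13 (1R)-1-(1-hydroxyethyl)-4-methylcyclohex-3-en-1-yl 4-methoxy-3,5-bis(3-methylbut-2-en-1-yl)benzoate, mixture of epimers at the carbinol carbon
Conditions: MeTi(OiPr)3 (1.5 equiv), THF, −40 → 0 °C; aq. NH4Cl, 0 °C; crude taken on at once
Reagents that add atoms: methyltitanium triisopropoxide, C[Ti](OC(C)C)(OC(C)C)OC(C)C
Why: Chemoselective 1,2-addition of a non-basic methyltitanium reagent to the aldehyde (Reetz-type organotitanium addition); the aryl ester is ignored, the weakly nucleophilic titanium alkoxide should not trigger 1,2-acyl migration, and the uncontrolled carbinol centre is erased in step 8.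

**Step 8**
Reactants: 13 (1R)-1-(1-hydroxyethyl)-4-methylcyclohex-3-en-1-yl 4-methoxy-3,5-bis(3-methylbut-2-en-1-yl)benzoate
Product: 14 (1R)-1-acetyl-4-methylcyclohex-3-en-1-yl 4-methoxy-3,5-bis(3-methylbut-2-en-1-yl)benzoate
Conditions: Dess–Martin periodinane (1.3 equiv), CH2Cl2, 0 °C → rt
Reagents that add atoms: none
Why: Dess–Martin oxidation of the secondary alcohol under near-neutral conditions that leave the alkenes and the ester alone; C1 is quaternary and cannot epimerise next to the new ketone.

**Step 9**
Reactants: 14 (1R)-1-acetyl-4-methylcyclohex-3-en-1-yl 4-methoxy-3,5-bis(3-methylbut-2-en-1-yl)benzoate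
Product: 15 (1R)-4-methyl-1-(prop-1-en-2-yl)cyclohex-3-en-1-yl 4-methoxy-3,5-bis(3-methylbut-2-en-1-yl)benzoate
Conditions: Cp2Ti(μ-Cl)(μ-CH2)AlMe2 (1.2 equiv), pyridine (0.2 equiv), THF/toluene, −40 → 0 °C
Reagents that add atoms: Tebbe reagent, C[Al-]1(C)C[Ti]([Cl+]1)(C2C=CC=C2)C3C=CC=C3
Why: Tebbe methylenation ([2+2] addition of the titanium methylidene to the ketone and cycloreversion of the oxatitanacyclobutane) is non-basic, so the enolisable α-acyloxy ketone should neither enolise nor suffer O→C acyl transfer; at low temperature the ketone reacts ahead of the hindered tertiary aroate, and pyridine ties up Me2AlCl so the new tertiary allylic ester does not ionise.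

**Step 10**
Reactants: 15 (1R)-4-methyl-1-(prop-1-en-2-yl)cyclohex-3-en-1-yl 4-methoxy-3,5-bis(3-methylbut-2-en-1-yl)benzoate
Product: 16 (1R)-4-methyl-1-(propan-2-yl)cyclohex-3-en-1-yl 4-methoxy-3,5-bis(3-methylbut-2-en-1-yl)benzoate (target)
Conditions: H2 (1 atm), RhCl(PPh3)3 (10 mol %), benzene, rt; stopped after uptake of one equivalent
Reagents that add atoms: none
Why: Homogeneous hydrogenation with RhCl(PPh3)3 discriminates by alkene substitution, so the 1,1-disubstituted isopropenyl group should be reduced ahead of the three trisubstituted alkenes; the neutral rhodium catalyst should not ionise the tertiary allylic ester.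

**Compound list**

1 | 3,5-dibromo-4-hydroxybenzoic acid | OC(=O)c1cc(Br)c(O)c(Br)c1 | starting material
2 | methyl 3,5-dibromo-4-methoxybenzoate | COC(=O)c1cc(Br)c(OC)c(Br)c1 | intermediate
3 | tributyl(3-methylbut-2-en-1-yl)stannane | CCCC[Sn](CCCC)(CCCC)CC=C(C)C | starting material
4 | methyl 4-methoxy-3,5-bis(3-methylbut-2-en-1-yl)benzoate | COC(=O)c1cc(CC=C(C)C)c(OC)c(CC=C(C)C)c1 | intermediate
5 | 4-methoxy-3,5-bis(3-methylbut-2-en-1-yl)benzoic acid | COc1c(CC=C(C)C)cc(C(=O)O)cc1CC=C(C)C | intermediate
6 | 2,2-dimethyl-1,3-dioxan-5-one | CC1(C)OCC(=O)CO1 | starting material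
7 | 4-methoxy-3,5-bis(3-methylbut-2-en-1-yl)benzoyl chloride | COc1c(CC=C(C)C)cc(C(Cl)=O)cc1CC=C(C)C | intermediate
8 | potassium 2,2-dimethyl-4H-1,3-dioxin-5-olate | CC1(C)OCC([O-])=CO1.[K+] | intermediate
9 | 2,2-dimethyl-4H-1,3-dioxin-5-yl 4-methoxy-3,5-bis(3-methylbut-2-en-1-yl)benzoate | COc1c(CC=C(C)C)cc(C(=O)OC2=COC(C)(C)OC2)cc1CC=C(C)C | intermediate
10 | 3-oxoprop-1-en-2-yl 4-methoxy-3,5-bis(3-methylbut-2-en-1-yl)benzoate | COc1c(CC=C(C)C)cc(C(=O)OC(=C)C=O)cc1CC=C(C)C | intermediate
11 | isoprene (2-methylbuta-1,3-diene) | C=CC(C)=C | starting material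
12 | (1R)-1-formyl-4-methylcyclohex-3-en-1-yl 4-methoxy-3,5-bis(3-methylbut-2-en-1-yl)benzoate | COc1c(CC=C(C)C)cc(C(=O)O[C@@]2(C=O)CC=C(C)CC2)cc1CC=C(C)C | intermediate
13 | (1R)-1-(1-hydroxyethyl)-4-methylcyclohex-3-en-1-yl 4-methoxy-3,5-bis(3-methylbut-2-en-1-yl)benzoate, mixture of epimers at the carbinol carbon | COc1c(CC=C(C)C)cc(C(=O)O[C@@]2(C(C)O)CC=C(C)CC2)cc1CC=C(C)C | intermediate
14 | (1R)-1-acetyl-4-methylcyclohex-3-en-1-yl 4-methoxy-3,5-bis(3-methylbut-2-en-1-yl)benzoate | COc1c(CC=C(C)C)cc(C(=O)O[C@@]2(C(C)=O)CC=C(C)CC2)cc1CC=C(C)C | intermediate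
15 | (1R)-4-methyl-1-(prop-1-en-2-yl)cyclohex-3-en-1-yl 4-methoxy-3,5-bis(3-methylbut-2-en-1-yl)benzoate | COc1c(CC=C(C)C)cc(C(=O)O[C@@]2(C(C)=C)CC=C(C)CC2)cc1CC=C(C)C | intermediate
16 | (1R)-4-methyl-1-(propan-2-yl)cyclohex-3-en-1-yl 4-methoxy-3,5-bis(3-methylbut-2-en-1-yl)benzoate | COc1c(CC=C(C)C)cc(C(=O)O[C@@]2(C(C)C)CC=C(C)CC2)cc1CC=C(C)C | target

**Step count**

Total: 10 steps. Longest linear sequence: 10 steps (1 → 16).

**Steps most likely to fail, with fallbacks**

Step 6. The risk is poor facial discrimination with the acyclic, less reactive diene, or a cycloaddition slow enough for the acrolein to polymerise first. The fallback gives up the cycloaddition and takes the ring from the chiral pool. It sets out from acid 5, which is converted as in step 4 into aroyl chloride 7. Commercial (1R)-4-methyl-1-(propan-2-yl)cyclohex-3-en-1-ol ((R)-terpinen-4-ol) F1 is deprotonated with n-BuLi (THF, −78 → 0 °C) to lithium (1R)-4-methyl-1-(propan-2-yl)cyclohex-3-en-1-olate F2. This tertiary alkoxide is acylated by 7 (THF, 0 °C → rt), and the sequence comes back to the route at target 16; steps 5 to 10 then fall away.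

Step 10. The risk is loss of chemoselectivity: hindrance from the quaternary C1 slows the isopropenyl group and narrows its rate advantage over the prenyl alkenes, so over-reduction may compete. The fallback replaces hydrogenation by hydroboration and deoxygenation, and sets out from 15. 9-BBN (THF, rt), which should differentiate 1,1-disubstituted from trisubstituted alkenes strongly, gives the alkylborane (1R)-1-[1-(9-borabicyclo[3.3.1]nonan-9-yl)propan-2-yl]-4-methylcyclohex-3-en-1-yl 4-methoxy-3,5-bis(3-methylbut-2-en-1-yl)benzoate F3. Oxidation in the same flask with NaBO3·4H2O (rt, near-neutral to limit 1,3-acyl migration) gives the primary alcohol (1R)-1-(1-hydroxypropan-2-yl)-4-methylcyclohex-3-en-1-yl 4-methoxy-3,5-bis(3-methylbut-2-en-1-yl)benzoate F4; its extra stereocentre disappears later. I2, PPh3 and imidazole (CH2Cl2, 0 °C) convert it into the iodide (1R)-1-(1-iodopropan-2-yl)-4-methylcyclohex-3-en-1-yl 4-methoxy-3,5-bis(3-methylbut-2-en-1-yl)benzoate F5. Hydride displacement with NaBH4 in DMSO (60 °C), which leaves the hindered aroate alone, comes back to the route at 16.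

Step 9. The risk is slow methylenation at the hindered carbonyl, leaving room for attack on the ester or for Lewis-acid ionisation of the allylic ester product. The fallback builds the alkene by addition and elimination, and sets out from 14. MeMgBr with CeCl3 (THF, −78 °C, cold quench) adds to the ketone without enolisation and gives the tertiary alcohol (1R)-1-(2-hydroxypropan-2-yl)-4-methylcyclohex-3-en-1-yl 4-methoxy-3,5-bis(3-methylbut-2-en-1-yl)benzoate F6. Dehydration with Burgess reagent (toluene, 50 °C) can only take a proton from a methyl group, because the other neighbour is quaternary, and comes back to the route at 15.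

**Further compounds**

F1 | step 6 | (1R)-4-methyl-1-(propan-2-yl)cyclohex-3-en-1-ol ((R)-terpinen-4-ol, purchased) | O[C@@]1(C(C)C)CC=C(C)CC1
F2 | step 6 | lithium (1R)-4-methyl-1-(propan-2-yl)cyclohex-3-en-1-olate | [Li+].[O-][C@@]1(C(C)C)CC=C(C)CC1
F3 | step 10 | (1R)-1-[1-(9-borabicyclo[3.3.1]nonan-9-yl)propan-2-yl]-4-methylcyclohex-3-en-1-yl 4-methoxy-3,5-bis(3-methylbut-2-en-1-yl)benzoate | COc1c(CC=C(C)C)cc(C(=O)O[C@@]2(C(C)CB3C4CCCC3CCC4)CC=C(C)CC2)cc1CC=C(C)C
F4 | step 10 | (1R)-1-(1-hydroxypropan-2-yl)-4-methylcyclohex-3-en-1-yl 4-methoxy-3,5-bis(3-methylbut-2-en-1-yl)benzoate | COc1c(CC=C(C)C)cc(C(=O)O[C@@]2(C(C)CO)CC=C(C)CC2)cc1CC=C(C)C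
F5 | step 10 | (1R)-1-(1-iodopropan-2-yl)-4-methylcyclohex-3-en-1-yl 4-methoxy-3,5-bis(3-methylbut-2-en-1-yl)benzoate | COc1c(CC=C(C)C)cc(C(=O)O[C@@]2(C(C)CI)CC=C(C)CC2)cc1CC=C(C)C
F6 | step 9 | (1R)-1-(2-hydroxypropan-2-yl)-4-methylcyclohex-3-en-1-yl 4-methoxy-3,5-bis(3-methylbut-2-en-1-yl)benzoate | COc1c(CC=C(C)C)cc(C(=O)O[C@@]2(C(C)(C)O)CC=C(C)CC2)cc1CC=C(C)C
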